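**Plan**
1. The last cut removes four benzyl ethers. The strategic cut is the bond between C6' of the central resorcinol ring and the CH2 group on C6 of the 2-pyranone ring.
2. That CH2 is the methyl group of triacetic acid lactone. Its C–H bonds are acidified through C6=C5–C4=C3–C2=O of the pyranone ring, so the intact O-benzyl pyranone can serve as a C–H nucleophile (extended zinc dienolate) and be joined by palladium to an aryl bromide without prior functionalisation.
3. The other half is a 6'-bromoflavone. Its chromone ring is cut at O1–C2 (oxidative cyclisation of a 2'-hydroxychalcone) and at C2–C3 (Claisen–Schmidt condensation). The bromine meta to both oxygens, a position closed to electrophilic substitution, comes from 5-bromoresorcinol dibenzyl ether by Vilsmeier–Haack formylation.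
4. Forward order: A-ring ketone and B-ring aldehyde, chalcone, chromone ring, aryl–CH2 coupling with the preformed pyranone ring, global debenzylation.
5. No stereochemistry has to be set: the target has no stereocentre.

Key step: step 6

Remark: the aryl–chromone axis is flanked on the chromone side only by O1 and C3–H and is taken to rotate freely, so the target is treated as achiral and is made as such.

**Step 1**
Reactants: 1 1-(2,4-dihydroxy-6-methylphenyl)ethan-1-one
Product: 2 1-[4-(benzyloxy)-2-hydroxy-6-methylphenyl]ethan-1-one
Conditions: BnBr (1.05 equiv), K2CO3 (1.2 equiv), acetone, reflux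
Reagents that add atoms: benzyl bromide, BrCc1ccccc1
Why: Williamson etherification should occur only at the 4-OH, because the 2-OH is held in a hydrogen bond to the acetyl carbonyl and is the less acidic and less nucleophilic phenol.

**Step 2**
Reactants: 3 1,3-bis(benzyloxy)-5-bromobenzene
Product: 5 2,4-bis(benzyloxy)-6-bromobenzaldehyde, via iminium chloride 4 (not isolated)
Conditions: POCl3 (1.5 equiv), DMF, 0 to 90 °C; then H2O, 0 °C to rt
Reagents that add atoms: N,N-dimethylformamide, CN(C)C=O; water, O
Why: Vilsmeier–Haack formylation should attack the position para to one benzyloxy group and ortho to the other (next to bromine) rather than the doubly flanked position between the two benzyloxy groups, as is known for 5-bromoresorcinol diethers, and hydrolysis of iminium salt 4 releases the aldehyde.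

**Step 3**
Reactants: 2 1-[4-(benzyloxy)-2-hydroxy-6-methylphenyl]ethan-1-one; 5 2,4-bis(benzyloxy)-6-bromobenzaldehyde
Product: 6 (2E)-1-[4-(benzyloxy)-2-hydroxy-6-methylphenyl]-3-[2,4-bis(benzyloxy)-6-bromophenyl]prop-2-en-1-one
Conditions: KOH (50% aq.), EtOH/THF, rt
Reagents that add atoms: none
Why: Claisen–Schmidt condensation of the methyl ketone enolate with the non-enolisable aldehyde, followed by E1cB loss of water, should give the conjugated (E)-enone under thermodynamic control.

**Step 4**
Reactants: 6 (2E)-1-[4-(benzyloxy)-2-hydroxy-6-methylphenyl]-3-[2,4-bis(benzyloxy)-6-bromophenyl]prop-2-en-1-one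
Product: 7 7-(benzyloxy)-2-[2,4-bis(benzyloxy)-6-bromophenyl]-5-methyl-4H-chromen-4-one
Conditions: I2 (10 mol%), DMSO, 130 °C
Reagents that add atoms: none
Why: The iodine/DMSO oxidative cyclisation of 2'-hydroxychalcones (oxa-Michael closure at the β-carbon, α-iodination and loss of HI, with DMSO re-oxidising HI) is the standard flavone synthesis and should tolerate benzyl ethers and the aryl bromide.

**Step 5**
Reactants: 8 4-hydroxy-6-methyl-2H-pyran-2-one (triacetic acid lactone)
Product: 9 4-(benzyloxy)-6-methyl-2H-pyran-2-one
Conditions: BnBr (1.1 equiv), K2CO3 (1.2 equiv), DMF, 50 °C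
Reagents that add atoms: benzyl bromide, BrCc1ccccc1
Why: O-alkylation of the acidic vinylogous carboxylic acid (4-OH) with a benzylic halide should give the 4-benzyloxy-2-pyranone, in line with the known preparation of 4-alkoxy-6-methyl-2-pyranones.

**Step 6**
Reactants: 9 4-(benzyloxy)-6-methyl-2H-pyran-2-one; 7 7-(benzyloxy)-2-[2,4-bis(benzyloxy)-6-bromophenyl]-5-methyl-4H-chromen-4-one
Product: 12 7-(benzyloxy)-2-[2,4-bis(benzyloxy)-6-{[4-(benzyloxy)-2-oxo-2H-pyran-6-yl]methyl}phenyl]-5-methyl-4H-chromen-4-one, via lithium dienolate 10 (not isolated), via zinc dienolate 11 (not isolated)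
Conditions: 9 (1.5 equiv), LiHMDS (1.45 equiv), THF, −78 °C; ZnCl2 (1.6 equiv), −78 °C to rt; then 7 (1.0 equiv), Pd(dba)2 (5 mol%), Q-Phos (5 mol%), THF, rt to 50 °C
Reagents that add atoms: none
Why: Proposed new method: LiHMDS removes a proton from the 6-methyl group of 9, which is acidified through C6=C5–C4=C3–C2=O, to give the extended dienolate 10; zinc chloride converts it into the weakly basic zinc dienolate 11, and a Pd(0)/Q-Phos catalyst inserts into the C6'–Br bond of 7, takes over the dienolate from zinc and reductively eliminates to form the aryl–CH2 bond. The closest known reaction types are the palladium-catalysed α-arylation of zinc (Reformatsky-type) ester enolates, the γ-arylation of metal dienolates of unsaturated esters and lactones and the Negishi coupling of benzylic zinc halides; the new element is the transfer to the ε-terminus of a 6-methyl-2-pyranone. No ring is closed and no stereocentre is formed in this step. Site selectivity for the exocyclic CH2 over C3, C5 and oxygen is needed and should follow from the preference of palladium for the unhindered primary terminus, where C–C bond formation restores the conjugated 2-pyranone, in line with the alkylations and aldol additions of this anion. Mono-arylation should be secured by the zinc dienolate, which is too weakly basic to deprotonate the more acidic product, and by the ortho-chromonyl group that shields the new benzylic carbon. The chromone should survive because no free amide base or lithium enolate is left when 7 is added (no attack at C2, no metalation of the 5-methyl group), because its C4 carbonyl is a hindered vinylogous ester that zinc enolates do not attack, and because the low temperature disfavours a 1,4-palladium shift from C6' to C3.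

**Step 7**
Reactants: 12 7-(benzyloxy)-2-[2,4-bis(benzyloxy)-6-{[4-(benzyloxy)-2-oxo-2H-pyran-6-yl]methyl}phenyl]-5-methyl-4H-chromen-4-one
Product: 13 7-hydroxy-2-[2,4-dihydroxy-6-[(4-hydroxy-2-oxo-2H-pyran-6-yl)methyl]phenyl]-5-methyl-4H-chromen-4-one
Conditions: H2 (1 atm), 10% Pd/C, THF/MeOH, rt, stopped as soon as debenzylation is complete
Reagents that add atoms: none
Why: Hydrogenolysis of the three aryl benzyl ethers and of the vinylogous benzyl ester on the pyranone is a standard global deprotection that should leave the chromone, the 2-pyranone and the diarylmethane-type CH2 untouched at 1 atm and room temperature.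

**Compound list**
1 | 1-(2,4-dihydroxy-6-methylphenyl)ethan-1-one | CC(=O)c1c(C)cc(O)cc1O | starting material
2 | 1-[4-(benzyloxy)-2-hydroxy-6-methylphenyl]ethan-1-one | CC(=O)c1c(C)cc(OCc2ccccc2)cc1O | intermediate
3 | 1,3-bis(benzyloxy)-5-bromobenzene | Brc1cc(OCc2ccccc2)cc(OCc2ccccc2)c1 | starting material
4 | N-{[2,4-bis(benzyloxy)-6-bromophenyl]methylidene}-N-methylmethanaminium chloride (not isolated) | C[N+](C)=Cc1c(Br)cc(OCc2ccccc2)cc1OCc1ccccc1.[Cl-] | intermediate
5 | 2,4-bis(benzyloxy)-6-bromobenzaldehyde | O=Cc1c(Br)cc(OCc2ccccc2)cc1OCc1ccccc1 | intermediate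
6 | (2E)-1-[4-(benzyloxy)-2-hydroxy-6-methylphenyl]-3-[2,4-bis(benzyloxy)-6-bromophenyl]prop-2-en-1-one | Cc1cc(OCc2ccccc2)cc(O)c1C(=O)/C=C/c1c(Br)cc(OCc2ccccc2)cc1OCc1ccccc1 | intermediate
7 | 7-(benzyloxy)-2-[2,4-bis(benzyloxy)-6-bromophenyl]-5-methyl-4H-chromen-4-one | Cc1cc(OCc2ccccc2)cc2oc(-c3c(Br)cc(OCc4ccccc4)cc3OCc3ccccc3)cc(=O)c12 | intermediate
8 | 4-hydroxy-6-methyl-2H-pyran-2-one (triacetic acid lactone) | Cc1cc(O)cc(=O)o1 | starting material
9 | 4-(benzyloxy)-6-methyl-2H-pyran-2-one | Cc1cc(OCc2ccccc2)cc(=O)o1 | intermediate
10 | lithium 4-(benzyloxy)-6-methylidene-6H-pyran-2-olate (not isolated) | C=C1C=C(OCc2ccccc2)C=C(O[Li])O1 | intermediate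
11 | chloro{[4-(benzyloxy)-2-oxo-2H-pyran-6-yl]methyl}zinc (not isolated) | Cl[Zn]Cc1cc(OCc2ccccc2)cc(=O)o1 | intermediate
12 | 7-(benzyloxy)-2-[2,4-bis(benzyloxy)-6-{[4-(benzyloxy)-2-oxo-2H-pyran-6-yl]methyl}phenyl]-5-methyl-4H-chromen-4-one | Cc1cc(OCc2ccccc2)cc2oc(-c3c(Cc4cc(OCc5ccccc5)cc(=O)o4)cc(OCc4ccccc4)cc3OCc3ccccc3)cc(=O)c12 | intermediate
13 | 7-hydroxy-2-[2,4-dihydroxy-6-[(4-hydroxy-2-oxo-2H-pyran-6-yl)methyl]phenyl]-5-methyl-4H-chromen-4-one | Cc1cc(O)cc2oc(-c3c(O)cc(O)cc3Cc3cc(O)cc(=O)o3)cc(=O)c12 | target

**Step count and risks**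
Total steps: 7. Longest linear sequence: 5 steps (steps 2, 3, 4, 6, 7 from 3, or steps 1, 3, 4, 6, 7 from 1).

Steps most likely to fail:

1. Step 6 (proposed new method). The dienolate may be transferred to palladium and coupled at the wrong site (C3, C5 or oxygen), oxidative addition at the hindered C6'–Br bond may be slow, or the nucleophile may attack the chromone. The fallback uses known chemistry with reversed polarity, setting out from 7 and 9 and returning to the route at 12. Miyaura borylation of 7 (B2pin2, Pd(dppf)Cl2, KOAc, dioxane, 90 °C) should give the aryl boronate 7-(benzyloxy)-2-[2,4-bis(benzyloxy)-6-(4,4,5,5-tetramethyl-1,3,2-dioxaborolan-2-yl)phenyl]-5-methyl-4H-chromen-4-one F1. Wohl–Ziegler bromination of the 6-methyl group of 9 (NBS, AIBN, PhCF3, reflux), as practised on the 4-methoxy analogue, should give 4-(benzyloxy)-6-(bromomethyl)-2H-pyran-2-one F2; the O–CH2Ph hydrogens are deactivated toward bromine-atom abstraction because that oxygen belongs to a vinylogous ester. Suzuki–Miyaura coupling of F1 with the benzylic-type bromide F2 (Pd(PPh3)4, K3PO4, THF/H2O, 60 °C) should then give 12.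

2. Step 4. Oxa-Michael closure onto a β-carbon that bears a 2,6-disubstituted aryl group may be slow, and ring iodination of the electron-rich rings or acid-induced loss of a benzyl group may compete at 130 °C. The fallback builds the chromone by cyclodehydration of a 1,3-diketone (Baker–Venkataraman-type route), setting out from 5 and 2 and returning at 7. Pinnick oxidation of 5 (NaClO2, NaH2PO4, 2-methyl-2-butene, t-BuOH/H2O) should give 2,4-bis(benzyloxy)-6-bromobenzoic acid F3, and oxalyl chloride with catalytic DMF in CH2Cl2 should give 2,4-bis(benzyloxy)-6-bromobenzoyl chloride F4. C-acylation of the lithium dianion of 2 (LiHMDS, 3 equiv, THF, −78 °C to rt) with F4 should give 1-[4-(benzyloxy)-2-hydroxy-6-methylphenyl]-3-[2,4-bis(benzyloxy)-6-bromophenyl]propane-1,3-dione F5. Acid-catalysed cyclodehydration of F5 (p-TsOH, toluene, 90 °C) should close the ring to 7.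

3. Step 7. Over-reduction may occur once the benzyl groups are gone (saturation of the pyranone C5=C6 or the chromone C2=C3 bond), or the last benzyl groups may cleave slowly on a catalyst fouled by the polyphenol. The fallback replaces the reductive cleavage with a non-reductive, Lewis-acid-mediated benzyl transfer, setting out from 12 and arriving directly at 13: BCl3 (excess) and pentamethylbenzene in CH2Cl2 at −78 to 0 °C, followed by a methanol quench. Pentamethylbenzene traps the benzyl cations by Friedel–Crafts alkylation, so neither hydrogenation nor benzylation of the resorcinol ring or pyranone C3 can take place.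

**Further compounds**
F1 | step 6 | 7-(benzyloxy)-2-[2,4-bis(benzyloxy)-6-(4,4,5,5-tetramethyl-1,3,2-dioxaborolan-2-yl)phenyl]-5-methyl-4H-chromen-4-one | Cc1cc(OCc2ccccc2)cc2oc(-c3c(B4OC(C)(C)C(C)(C)O4)cc(OCc4ccccc4)cc3OCc3ccccc3)cc(=O)c12
F2 | step 6 | 4-(benzyloxy)-6-(bromomethyl)-2H-pyran-2-one | BrCc1cc(OCc2ccccc2)cc(=O)o1
F3 | step 4 | 2,4-bis(benzyloxy)-6-bromobenzoic acid | OC(=O)c1c(Br)cc(OCc2ccccc2)cc1OCc1ccccc1
F4 | step 4 | 2,4-bis(benzyloxy)-6-bromobenzoyl chloride | O=C(Cl)c1c(Br)cc(OCc2ccccc2)cc1OCc1ccccc1
F5 | step 4 | 1-[4-(benzyloxy)-2-hydroxy-6-methylphenyl]-3-[2,4-bis(benzyloxy)-6-bromophenyl]propane-1,3-dione | Cc1cc(OCc2ccccc2)cc(O)c1C(=O)CC(=O)c1c(Br)cc(OCc2ccccc2)cc1OCc1ccccc1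
F0 | step 7 | none | none
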